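The route rests on disconnecting the C9–C10 bond of the seven-membered ring: the bond between the neopentyl CH2 (C10) on the quaternary fusion carbon C1 and the vinylic carbon C9 of the C8=C9 alkene that finally carries the epoxide. Both carbons are handled as halides and joined by a nickel-catalysed reductive cross-electrophile coupling, which in one operation closes the cycloheptene ring onto the finished cyclopentane without touching a stereocentre. The cyclisation precursor is a cyclopentane carrying CH3 and CH2I on C1, the isopropyl carbinol at C4 and, on C5, a side chain with the C6 anisate and a (Z)-vinyl bromide; conjugate addition and aldol chemistry assemble it.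

Key step: step 11

Remark: carotane locants are used throughout (C1 quaternary fusion carbon, C2/C3 ring CH2, C4 isopropyl carbinol, C5 fusion CH, C6 ester carbon, C7 CH2, C8/C9 alkene or epoxide carbons, C10 CH2), and the phosphoramidite enantiomer in step 5 is assumed to be the one that delivers methyl to the Re face of the enone β-carbon.

Step 1
Reactants: 1 but-3-yn-1-ol; 2 trimethylaluminium; 3 N-bromosuccinimide
Product: 6 (Z)-4-bromo-3-methylbut-3-en-1-ol, via syn-carboalumination adduct 4 (not isolated), via chelated alkenylalane 5 (not isolated)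
Conditions: Me3Al (3 equiv), Cp2ZrCl2 (25 mol %), ClCH2CH2Cl, rt then reflux; then NBS, THF, −30 °C; aq. HCl
Reagents that add atoms: trimethylaluminium, C[Al](C)C; N-bromosuccinimide, O=C1CCC(=O)N1Br
Why: Zirconium-catalysed Negishi carboalumination followed by thermal, alkoxide-chelation-driven isomerisation of the alkenylalane (net anti-carbometalation) places aluminium cis to the CH2CH2O arm, and bromodealumination with retention should give the vinyl bromide with Br cis to the future C7.

Step 2
Reactants: 6 (Z)-4-bromo-3-methylbut-3-en-1-ol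
Product: 7 (Z)-4-bromo-3-methylbut-3-enal
Conditions: Dess–Martin periodinane, CH2Cl2, 0 °C; used crude at once
Reagents that add atoms: none
Why: Dess–Martin oxidation is neutral and fast, so the β,γ-unsaturated aldehyde should form without migration of the double bond into conjugation.

Step 3
Reactants: 8 3-bromocyclopent-2-en-1-one; 9 (tributylstannyl)methanol
Product: 10 3-(hydroxymethyl)cyclopent-2-en-1-one
Conditions: Pd(PPh3)4 (5 mol %), 1,4-dioxane, 90 °C
Reagents that add atoms: (tributylstannyl)methanol, OC[Sn](CCCC)(CCCC)CCCC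
Why: Stille coupling transfers the hydroxymethyl group to the activated vinyl bromide, so C10 enters already oxygenated and no alkene cleavage is needed later in the presence of the vinyl bromide.

Step 4
Reactants: 10 3-(hydroxymethyl)cyclopent-2-en-1-one; 11 tert-butyl(chloro)dimethylsilane
Product: 12 3-{[tert-butyl(dimethyl)silyl]oxymethyl}cyclopent-2-en-1-one
Conditions: imidazole, DMF, 0 °C to rt
Reagents that add atoms: tert-butyl(chloro)dimethylsilane, CC(C)(C)[Si](C)(C)Cl
Why: Standard silylation of a primary alcohol gives a bulky, non-chelating C10 ether that survives the organometallic steps and makes the C10 arm the larger group on C1.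

Step 5
Reactants: 12 3-{[tert-butyl(dimethyl)silyl]oxymethyl}cyclopent-2-en-1-one; 2 trimethylaluminium; 13 triethylsilyl trifluoromethanesulfonate
Product: 15 tert-butyl(dimethyl){[(1S)-1-methyl-3-(triethylsilyloxy)cyclopent-2-en-1-yl]methoxy}silane, via dimethylaluminium enolate 14 (not isolated)
Conditions: Me3Al (2 equiv), copper thiophene-2-carboxylate Cu(O2CC4H3S) (5 mol %), chiral phosphoramidite ligand (10 mol %), Et2O, −30 °C; then Et3SiOTf, −30 to 0 °C
Reagents that add atoms: trimethylaluminium, C[Al](C)C; triethylsilyl trifluoromethanesulfonate, CC[Si](CC)(CC)OS(=O)(=O)C(F)(F)F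
Why: Copper-catalysed asymmetric conjugate addition of a trialkylaluminium to a β-substituted cyclopentenone, in which the chiral copper–phosphoramidite complex delivers methyl to the Re face of the β-carbon to set C1 (S), and O-silylation of the aluminium enolate fixes the enolate regiochemistry at C4–C5.

Step 6
Reactants: 15 tert-butyl(dimethyl){[(1S)-1-methyl-3-(triethylsilyloxy)cyclopent-2-en-1-yl]methoxy}silane; 7 (Z)-4-bromo-3-methylbut-3-enal
Product: 18 (2S,3S)-2-[(1S,3Z)-4-bromo-1-hydroxy-3-methylbut-3-en-1-yl]-3-{[tert-butyl(dimethyl)silyl]oxymethyl}-3-methylcyclopentan-1-one, via lithium enolate 16 (not isolated), via chlorozinc enolate 17 (not isolated)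
Conditions: MeLi (1.05 equiv), THF, 0 °C to rt; ZnCl2, −78 °C; then 7 (fresh, 1.5 equiv), −78 °C; aq. NH4Cl
Reagents that add atoms: none
Why: Aldol addition of the regiodefined zinc enolate through a closed Zimmerman–Traxler chair, in which the cyclic (E)-enolate should give the anti aldol (C6 S relative to C5 S) and the aldehyde should approach C5 on the face opposite the bulkier silyloxymethyl arm of C1 (cis to CH3), while the weakly basic zinc enolate limits deprotonation of the aldehyde.

Step 7
Reactants: 18 (2S,3S)-2-[(1S,3Z)-4-bromo-1-hydroxy-3-methylbut-3-en-1-yl]-3-{[tert-butyl(dimethyl)silyl]oxymethyl}-3-methylcyclopentan-1-one; 19 isopropylmagnesium chloride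
Product: 20 (1R,2S,3S)-2-[(1S,3Z)-4-bromo-1-hydroxy-3-methylbut-3-en-1-yl]-3-{[tert-butyl(dimethyl)silyl]oxymethyl}-3-methyl-1-(propan-2-yl)cyclopentan-1-ol
Conditions: i-PrMgCl/CeCl3 (4 equiv each, premixed), THF, −78 to −20 °C; aq. NH4Cl
Reagents that add atoms: isopropylmagnesium chloride, CC(C)[Mg]Cl
Why: Organocerium 1,2-addition to a hindered, enolisable ketone, in which the first equivalent is consumed by the C6 hydroxyl and the isopropyl group should enter C4 on the face opposite the adjacent C5 side chain, leaving the C4 hydroxyl cis to that chain (C4 R).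

Step 8
Reactants: 20 (1R,2S,3S)-2-[(1S,3Z)-4-bromo-1-hydroxy-3-methylbut-3-en-1-yl]-3-{[tert-butyl(dimethyl)silyl]oxymethyl}-3-methyl-1-(propan-2-yl)cyclopentan-1-ol; 21 4-methoxybenzoyl chloride
Product: 22 (1S,3Z)-4-bromo-1-[(1S,2R,5S)-5-{[tert-butyl(dimethyl)silyl]oxymethyl}-2-hydroxy-5-methyl-2-(propan-2-yl)cyclopentyl]-3-methylbut-3-en-1-yl 4-methoxybenzoate
Conditions: pyridine, DMAP (cat.), CH2Cl2, 0 °C to rt
Reagents that add atoms: 4-methoxybenzoyl chloride, COc1ccc(cc1)C(Cl)=O
Why: DMAP-catalysed acylation should take the secondary C6 alcohol and leave the hindered tertiary C4 alcohol, and placing it after the ketone has gone means no β-acyloxy ketone prone to elimination is ever formed.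

Step 9
Reactants: 22 (1S,3Z)-4-bromo-1-[(1S,2R,5S)-5-{[tert-butyl(dimethyl)silyl]oxymethyl}-2-hydroxy-5-methyl-2-(propan-2-yl)cyclopentyl]-3-methylbut-3-en-1-yl 4-methoxybenzoate
Product: 23 (1S,3Z)-4-bromo-1-[(1S,2R,5S)-2-hydroxy-5-(hydroxymethyl)-5-methyl-2-(propan-2-yl)cyclopentyl]-3-methylbut-3-en-1-yl 4-methoxybenzoate
Conditions: HF·pyridine, THF/pyridine, 0 °C to rt
Reagents that add atoms: none
Why: Fluoride desilylation under mildly acidic conditions should free the primary C10 alcohol without ester cleavage or acyl migration, which a basic fluoride source could provoke.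

Step 10
Reactants: 23 (1S,3Z)-4-bromo-1-[(1S,2R,5S)-2-hydroxy-5-(hydroxymethyl)-5-methyl-2-(propan-2-yl)cyclopentyl]-3-methylbut-3-en-1-yl 4-methoxybenzoate; 24 iodine
Product: 25 (1S,3Z)-4-bromo-1-[(1S,2R,5S)-2-hydroxy-5-(iodomethyl)-5-methyl-2-(propan-2-yl)cyclopentyl]-3-methylbut-3-en-1-yl 4-methoxybenzoate
Conditions: I2, PPh3, imidazole, toluene, 70 °C
Reagents that add atoms: iodine, II
Why: Appel-type iodination, in which the primary alcohol forms the alkoxyphosphonium salt and is displaced by iodide (heating compensates for the neopentyl position), while the tertiary alcohol is too hindered to be activated and, being trans to C10 on the ring, cannot close an ether.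

Step 11
Reactants: 25 (1S,3Z)-4-bromo-1-[(1S,2R,5S)-2-hydroxy-5-(iodomethyl)-5-methyl-2-(propan-2-yl)cyclopentyl]-3-methylbut-3-en-1-yl 4-methoxybenzoate
Product: 26 (3R,3aS,4S,8aR)-3-hydroxy-6,8a-dimethyl-3-(propan-2-yl)-1,2,3,3a,4,5,8,8a-octahydroazulen-4-yl 4-methoxybenzoate
Conditions: NiBr2(dme) (20 mol %), 4,4′-di-tert-butyl-2,2′-bipyridine (24 mol %), Mn powder (3 equiv), NaI (0.5 equiv), DMA (0.01 M), 40 °C
Reagents that add atoms: none
Why: Zerovalent nickel, generated from NiBr2(dme) and Mn, inserts into the C9–Br bond with retention of geometry, low-valent nickel abstracts iodine from C10 to give a primary radical that the vinylnickel centre captures, and reductive elimination from the trivalent alkyl(vinyl)nickel species forms C9–C10 while Mn regenerates the catalyst. The closest known reaction type is the nickel-catalysed reductive cross-electrophile coupling of alkyl iodides with vinyl bromides, applied here within one molecule. The cycloheptene ring (ring B) closes by C(sp3)–C(sp2) reductive elimination from an eight-membered nickelacycle, formally a 7-endo closure at C9, and it is necessarily trans-fused because C10 and the C5 side chain already sit on opposite faces of the cyclopentane. No stereocentre is formed or disturbed. The step needs chemoselectivity (insertion at the vinyl bromide, halogen abstraction at the alkyl iodide) and retention of the Z geometry that holds Br cis to C7; the two different carbon–halogen bond types secure the first, the stereoretentive vinyl–nickel chemistry the second, and the quaternary C1 excludes β-hydride elimination. High dilution should favour ring closure over dimerisation, and the free tertiary alcohol and the anisate are inert to the nickel/manganese system.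

Step 12
Reactants: 26 (3R,3aS,4S,8aR)-3-hydroxy-6,8a-dimethyl-3-(propan-2-yl)-1,2,3,3a,4,5,8,8a-octahydroazulen-4-yl 4-methoxybenzoate; 27 3-chloroperoxybenzoic acid
Product: 28 CNP0235939.1, the 8,9-epoxide of 26 with the oxirane oxygen trans to the C1 methyl (C1 R, C4 R, C5 S, C6 S, C8 R, C9 S)
Conditions: mCPBA, NaHCO3, CH2Cl2, 0 °C
Reagents that add atoms: 3-chloroperoxybenzoic acid, OOC(=O)c1cccc(Cl)c1
Why: Prilezhaev epoxidation of the trisubstituted C8=C9 alkene, in which the peracid should approach the face opposite the axial C1 methyl and set C8 (R) and C9 (S) together by syn oxygen transfer, with bicarbonate buffering against acid-promoted opening by the C4 hydroxyl.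

Compound list
1 | but-3-yn-1-ol | C#CCCO | starting material
2 | trimethylaluminium | C[Al](C)C | starting material
3 | N-bromosuccinimide | O=C1CCC(=O)N1Br | starting material
4 | syn-carboalumination adduct, (E)-alkenylalane of the aluminium alkoxide | C[Al](C)/C=C(\C)CCO[Al](C)C | intermediate
5 | chelated (Z)-alkenylalane, six-membered oxa-aluminacycle | CC1=C[Al](C)OCC1 | intermediate
6 | (Z)-4-bromo-3-methylbut-3-en-1-ol | OCC/C(C)=C\Br | intermediate
7 | (Z)-4-bromo-3-methylbut-3-enal | O=CC/C(C)=C\Br | intermediate
8 | 3-bromocyclopent-2-en-1-one | O=C1CCC(Br)=C1 | starting material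
9 | (tributylstannyl)methanol | OC[Sn](CCCC)(CCCC)CCCC | starting material
10 | 3-(hydroxymethyl)cyclopent-2-en-1-one | O=C1CCC(CO)=C1 | intermediate
11 | tert-butyl(chloro)dimethylsilane | CC(C)(C)[Si](C)(C)Cl | starting material
12 | 3-{[tert-butyl(dimethyl)silyl]oxymethyl}cyclopent-2-en-1-one | O=C1CCC(CO[Si](C)(C)C(C)(C)C)=C1 | intermediate
13 | triethylsilyl trifluoromethanesulfonate | CC[Si](CC)(CC)OS(=O)(=O)C(F)(F)F | starting material
14 | dimethylaluminium enolate of (S)-3-(silyloxymethyl)-3-methylcyclopentanone | C[Al](C)OC1=C[C@@](C)(CO[Si](C)(C)C(C)(C)C)CC1 | intermediate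
15 | tert-butyl(dimethyl){[(1S)-1-methyl-3-(triethylsilyloxy)cyclopent-2-en-1-yl]methoxy}silane | CC[Si](CC)(CC)OC1=C[C@@](C)(CO[Si](C)(C)C(C)(C)C)CC1 | intermediate
16 | lithium enolate corresponding to 15 | [Li]OC1=C[C@@](C)(CO[Si](C)(C)C(C)(C)C)CC1 | intermediate
17 | chlorozinc enolate corresponding to 15 | Cl[Zn]OC1=C[C@@](C)(CO[Si](C)(C)C(C)(C)C)CC1 | intermediate
18 | (2S,3S)-2-[(1S,3Z)-4-bromo-1-hydroxy-3-methylbut-3-en-1-yl]-3-{[tert-butyl(dimethyl)silyl]oxymethyl}-3-methylcyclopentan-1-one | O=C1CC[C@](C)(CO[Si](C)(C)C(C)(C)C)[C@H]1[C@@H](O)C/C(C)=C\Br | intermediate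
19 | isopropylmagnesium chloride | CC(C)[Mg]Cl | starting material
20 | (1R,2S,3S)-2-[(1S,3Z)-4-bromo-1-hydroxy-3-methylbut-3-en-1-yl]-3-{[tert-butyl(dimethyl)silyl]oxymethyl}-3-methyl-1-(propan-2-yl)cyclopentan-1-ol | O[C@@]1(C(C)C)CC[C@](C)(CO[Si](C)(C)C(C)(C)C)[C@H]1[C@@H](O)C/C(C)=C\Br | intermediate
21 | 4-methoxybenzoyl chloride | COc1ccc(cc1)C(Cl)=O | starting material
22 | (1S,3Z)-4-bromo-1-[(1S,2R,5S)-5-{[tert-butyl(dimethyl)silyl]oxymethyl}-2-hydroxy-5-methyl-2-(propan-2-yl)cyclopentyl]-3-methylbut-3-en-1-yl 4-methoxybenzoate | O[C@@]1(C(C)C)CC[C@](C)(CO[Si](C)(C)C(C)(C)C)[C@H]1[C@@H](OC(=O)c2ccc(OC)cc2)C/C(C)=C\Br | intermediate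
23 | (1S,3Z)-4-bromo-1-[(1S,2R,5S)-2-hydroxy-5-(hydroxymethyl)-5-methyl-2-(propan-2-yl)cyclopentyl]-3-methylbut-3-en-1-yl 4-methoxybenzoate | O[C@@]1(C(C)C)CC[C@](C)(CO)[C@H]1[C@@H](OC(=O)c2ccc(OC)cc2)C/C(C)=C\Br | intermediate
24 | iodine | II | starting material
25 | (1S,3Z)-4-bromo-1-[(1S,2R,5S)-2-hydroxy-5-(iodomethyl)-5-methyl-2-(propan-2-yl)cyclopentyl]-3-methylbut-3-en-1-yl 4-methoxybenzoate (cyclisation precursor) | Br/C=C(C)\C[C@H](OC(=O)c1ccc(OC)cc1)[C@H]2[C@](O)(C(C)C)CC[C@]2(C)CI | intermediate
26 | (3R,3aS,4S,8aR)-3-hydroxy-6,8a-dimethyl-3-(propan-2-yl)-1,2,3,3a,4,5,8,8a-octahydroazulen-4-yl 4-methoxybenzoate (des-epoxy target) | COc1ccc(cc1)C(=O)O[C@H]1CC(C)=CC[C@@]2(C)CC[C@@](O)(C(C)C)[C@H]12 | intermediate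
27 | 3-chloroperoxybenzoic acid | OOC(=O)c1cccc(Cl)c1 | starting material
28 | CNP0235939.1, 8,9-epoxide of 26 with oxygen trans to the C1 methyl | COc1ccc(C(=O)O[C@H]2C[C@@]3(C)O[C@H]3C[C@@]3(C)CC[C@@](O)(C(C)C)[C@H]23)cc1 | target

Total step count: 12. Longest linear sequence: 10 steps (8 to 28, steps 3–12); the aldehyde 7 is made in 2 steps and joins at step 6.

Steps most likely to fail

Step 11. The C10 radical may be lost before nickel captures it, by reduction to the methyl compound, by 1,5-hydrogen transfer from the allylic C7, or by intermolecular coupling, so that ring closure stalls. The fallback sets out from 25 and comes back at 26, making the same bond by a polar palladium route. Zinc insertion into the C10–I bond (activated Zn dust, LiCl, THF, 40 °C) would give the neopentylzinc iodide F1, which has no β-hydrogen and is expected to tolerate the hindered tertiary hydroxyl on the time scale of the coupling. Intramolecular Negishi coupling with the vinyl bromide (Pd(OAc)2, SPhos, THF, 50 °C, slow addition) should then close the cycloheptene with retention of alkene geometry.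

Step 6. Control at the carbinol carbon C6 may erode if the chair transition state competes with open ones, giving syn/anti mixtures, and proton transfer from the acidic CH2 of 7 would add to the loss.

Step 7. The metal aldolate formed from the free C6 hydroxyl may fragment by retro-aldol, or the ketone may be enolised or reduced by the secondary organometallic instead of undergoing addition. The fallback sets out from 18 and comes back at 20. The C6 hydroxyl is capped (Et3SiCl, imidazole, CH2Cl2) to give the triethylsilyl ether ketone F2. The same organocerium addition, now on a substrate with no acidic hydroxyl, should give the tertiary alcohol F3 with attack again opposite the C5 side chain. PPTS in MeOH at 0 °C then removes the secondary triethylsilyl group in the presence of the primary tert-butyldimethylsilyl ether.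

Further compounds
F1 | step 11 | neopentylzinc iodide derived from 25 (C10–ZnI, all stereocentres and the (Z)-vinyl bromide unchanged) | Br/C=C(C)\C[C@H](OC(=O)c1ccc(OC)cc1)[C@H]2[C@](O)(C(C)C)CC[C@]2(C)C[Zn]I
F2 | step 7 | C6 triethylsilyl ether of aldol 18 | O=C1CC[C@](C)(CO[Si](C)(C)C(C)(C)C)[C@H]1[C@@H](O[Si](CC)(CC)CC)C/C(C)=C\Br
F3 | step 7 | C6 triethylsilyl ether of diol 20 | O[C@@]1(C(C)C)CC[C@](C)(CO[Si](C)(C)C(C)(C)C)[C@H]1[C@@H](O[Si](CC)(CC)CC)C/C(C)=C\Br
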